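The germacrane ring is not cyclised end to end. It is derived from a 13-membered bis-allylic ether whose oxygen joins C6 and C12 of an oxidised farnesyl chain. The feature exploited is the C6 oxygen beside C7 with its three-carbon C11 branch on the ten-membered ring: with the isopropyl read as a hydrogenated isopropenyl, this is the homoallylic alcohol left by a [2,3]-Wittig shift. In one operation the shift forms C6-C7, cleaves O-C12, contracts the oxacycle to the carbocycle and sets C7 and a provisional C6 carbinol under relay from C3. Its precursor is the (3S)-hydroxy all-E 13-membered ether, built from prenol and geranyl acetate. The oxirane and the final C6 configuration follow afterwards.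

Key step: step 16

Remark: germacrane numbering is used for every intermediate (C1=C10 alkene, C3 senecioate carbon, C4-C5 oxirane, C6 acetate carbon, C7 isopropyl carbon, C12 the oxidised branch carbon, C14 and C15 the ring methyls); t-BuOOH, BaI2, the CBS catalyst and ethereal Zn(BH4)2 are assumed to be purchased or standard stock reagents.

Step 1
Reactants: 1 prenol (3-methylbut-2-en-1-ol)
Product: 2 prenyl tert-butyldiphenylsilyl ether
Conditions: TBDPSCl, imidazole, CH2Cl2, 0 °C to rt
Reagents that add atoms: tert-butyl(chloro)diphenylsilane, CC(C)(C)[Si](Cl)(c1ccccc1)c1ccccc1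
Why: Silyl ether formation at the primary alcohol; TBDPS is chosen because it survives the allylic oxidations, the organobarium addition, the borane reduction and the mild acid that later removes a TBS group.

Step 2
Reactants: 2 prenyl tert-butyldiphenylsilyl ether
Product: 4 (E)-4-(tert-butyldiphenylsilyloxy)-2-methylbut-2-enal (C3 to C6 plus C15), via allylic alcohol 3 (not isolated)
Conditions: SeO2 (cat.), t-BuOOH, salicylic acid (cat.), CH2Cl2, rt; then MnO2, CH2Cl2, rt on the filtered crude mixture
Reagents that add atoms: tert-butyl hydroperoxide, CC(C)(C)OO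
Why: Riley oxidation (ene reaction, then [2,3] shift of the allylseleninic acid) functionalises only the methyl trans to the CH2O chain, which fixes the E geometry of the future C4=C5 alkene, and MnO2 allylic oxidation converges the alcohol/aldehyde mixture on the enal.

Step 3
Reactants: 5 geranyl acetate
Product: 6 (2E,6E)-8-hydroxygeranyl acetate
Conditions: SeO2 (cat.), t-BuOOH, salicylic acid (cat.), CH2Cl2, 0 °C to rt
Reagents that add atoms: tert-butyl hydroperoxide, CC(C)(C)OO
Why: Riley oxidation picks the E-methyl of the distal, more electron-rich trisubstituted alkene (the alkene beside the acetate is deactivated), which installs the C12 oxygen with E geometry at the future C7=C11 bond.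

Step 4
Reactants: 6 (2E,6E)-8-hydroxygeranyl acetate
Product: 7 (2E,6E)-8-(tert-butyldimethylsilyloxy)geranyl acetate
Conditions: TBSCl, imidazole, CH2Cl2, 0 °C to rt
Reagents that add atoms: tert-butyl(chloro)dimethylsilane, CC(C)(C)[Si](C)(C)Cl
Why: Standard silylation; the TBS ether is orthogonal to the TBDPS ether of the other fragment because mild acid cleaves it far faster.

Step 5
Reactants: 7 (2E,6E)-8-(tert-butyldimethylsilyloxy)geranyl acetate
Product: 8 (2E,6E)-8-(tert-butyldimethylsilyloxy)geraniol
Conditions: K2CO3, MeOH, rt
Reagents that add atoms: none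
Why: Base-catalysed transesterification with methanol removes the acetate without touching the silyl ether or the alkenes.

Step 6
Reactants: 8 (2E,6E)-8-(tert-butyldimethylsilyloxy)geraniol
Product: 10 (2E,6E)-8-(tert-butyldimethylsilyloxy)geranyl chloride (C2, C1, C10 to C7, C11 to C14), via allylic mesylate 9 (not isolated)
Conditions: MsCl, 2,4,6-collidine, LiCl, DMF, 0 °C
Reagents that add atoms: lithium chloride, [Li+].[Cl-]; methanesulfonyl chloride, CS(=O)(=O)Cl (second chloride source)
Why: Mesylation followed in the same flask by SN2 exchange with chloride gives the primary allylic chloride without allylic transposition or loss of E geometry.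

Step 7
Reactants: 10 (2E,6E)-8-(tert-butyldimethylsilyloxy)geranyl chloride; 4 (E)-4-(tert-butyldiphenylsilyloxy)-2-methylbut-2-enal
Product: 12 racemic all-E open-chain C15 trienol (C3-OH; C6-OTBDPS; C12-OTBS), via allylbarium chloride 11 (not isolated)
Conditions: BaI2, Li, biphenyl, THF, rt; then 10, −78 °C; then 4, −78 °C; aq NH4Cl
Reagents that add atoms: none
Why: Carbonyl allylation with an allylbarium reagent, made from activated zerovalent barium at −78 °C, is known to take place at the alpha carbon of geranyl-type reagents with retention of alkene geometry and in 1,2 fashion on enals, so the C2-C3 bond should form with all three E alkenes intact; the new carbinol is racemic and is corrected in the next two steps.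

Step 8
Reactants: 12 racemic open-chain C15 trienol
Product: 13 open-chain C3 ketone (alpha-methyl enone)
Conditions: Dess–Martin periodinane (DMP), pyridine, CH2Cl2, 0 °C
Reagents that add atoms: none
Why: Dess–Martin oxidation with pyridine buffering converts the allylic carbinol into the enone under near-neutral conditions that do not pull the beta,gamma C1=C10 alkene into conjugation.

Step 9
Reactants: 13 open-chain C3 ketone
Product: 14 (3S)-trienol (C3-OH; C6-OTBDPS; C12-OTBS)
Conditions: (R)-2-methyl-CBS-oxazaborolidine (0.2 equiv), catecholborane, toluene, −78 °C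
Reagents that add atoms: none
Why: Corey–Bakshi–Shibata reduction: the alpha-methylalkenyl group acts as the large substituent and the allylic CH2 as the small one, so the (R)-catalyst should deliver hydride to the face that gives the 3S alcohol, and catecholborane at low temperature does not hydroborate the alkenes.

Step 10
Reactants: 14 (3S)-trienol
Product: 15 (3S)-C3 pivalate (C6-OTBDPS; C12-OTBS)
Conditions: PivCl, pyridine, DMAP (cat.), CH2Cl2, 0 °C to rt
Reagents that add atoms: pivaloyl chloride, CC(C)(C)C(=O)Cl
Why: Acylation of the only free hydroxyl; a pivalate is chosen because it resists mild acid, HF and NaH, cannot migrate to C6 across the E alkene, and is later removed by hydride, so that no oxidant or strong acid need touch the bis-allylic ether.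

Step 11
Reactants: 15 (3S)-C3 pivalate
Product: 16 C12 alcohol (C3-OPiv; C6-OTBDPS)
Conditions: PPTS, MeOH, rt
Reagents that add atoms: none
Why: Acid-catalysed methanolysis cleaves the primary TBS ether much faster than the bulkier, acid-stable primary TBDPS ether and leaves the pivalate alone (selective desilylation).

Step 12
Reactants: 16 C12 alcohol
Product: 18 C12 chloride (C3-OPiv; C6-OTBDPS), via C12 mesylate 17 (not isolated)
Conditions: MsCl, 2,4,6-collidine, LiCl, DMF, 0 °C
Reagents that add atoms: lithium chloride, [Li+].[Cl-]; methanesulfonyl chloride, CS(=O)(=O)Cl (second chloride source)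
Why: The same mesylate-to-chloride SN2 exchange converts the primary allylic C12 alcohol into the chloride without touching the hindered ester or the silyl ether.

Step 13
Reactants: 18 C12 chloride
Product: 19 seco chloro alcohol (C6-OH; C12-Cl; C3-OPiv)
Conditions: HF·pyridine, pyridine, THF, 0 °C to rt
Reagents that add atoms: none
Why: Fluoride desilylation under acidic conditions frees the C6 hydroxyl without forming an alkoxide or a nucleophilic fluoride salt that could displace the allylic chloride before high dilution is applied.

Step 14
Reactants: 19 seco chloro alcohol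
Product: 21 13-membered (E,E,E)-bis-allylic ether C3 pivalate, via sodium alkoxide 20 (not isolated)
Conditions: NaH, THF, 60 °C, syringe-pump addition of 19 (final concentration about 2 mM)
Reagents that add atoms: none
Why: Intramolecular Williamson etherification, a closure known for 13-membered ethers of farnesyl-type chloro alcohols: under high dilution the primary C6 alkoxide displaces the primary allylic C12 chloride by SN2, the E alkenes are not involved, and the blocked C3 oxygen cannot close a competing ten-membered ether.

Step 15
Reactants: 21 13-membered ether C3 pivalate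
Product: 22 (3S)-13-membered (E,E,E)-bis-allylic ether with free C3 hydroxyl
Conditions: i-Bu2AlH, CH2Cl2, −78 °C; aq KNaC4H4O6
Reagents that add atoms: none
Why: Reductive ester cleavage with an aluminium hydride releases the C3 hydroxyl while the bis-allylic ether and the alkenes stay inert, whereas oxidative unmasking of an arylmethyl ether would endanger the two prenyl-type ether carbons.

Step 16
Reactants: 22 (3S)-13-membered bis-allylic ether with free C3 hydroxyl
Product: 25 (3S,6R,7S)-germacra-1(10),4,11-triene-3,6-diol (both ring alkenes E; 6-OH trans to 7-isopropenyl), via lithium alkoxide 23 (not isolated), via dilithio species 24 (not isolated)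
Conditions: n-BuLi (1.05 equiv), THF, −78 °C; then s-BuLi (2.2 equiv), −78 to −30 °C; aq NH4Cl
Reagents that add atoms: none
Why: Proposed new method: n-BuLi first turns the C3 hydroxyl into a lithium alkoxide, s-BuLi then lithiates C6 (alpha to the ring oxygen and allylic to C4=C5), and the carbanion attacks C7 suprafacially through a five-membered envelope (C6, O, C12, C11, C7), forming C6-C7, cleaving O-C12 and moving the alkene to C11=C12. The closest known reaction type is the transannular [2,3]-Wittig ring contraction of 13-membered bis-allylic ethers to cyclodeca-1,5-dienols; what is untested is the dianion and the use of its C3 alkoxide as the controlling element. The ten-membered carbocycle is closed by sigmatropic contraction inside the macrocycle and not by an end-to-end cyclisation, so the two E ring alkenes pass through as spectators. C6 and C7 arise together: the E geometry of C7=C11 within the envelope gives the trans C6-OH/C7-isopropenyl pair, and the C3 alkoxide, held in a lithium aggregate with the allyl anion on the outer face of the C4-C5-C6 unit, leaves the inner face for bond formation with inversion at C6, which should lead to 6R,7S. The step needs lithiation at C6 and not at C12, which is secured because a C12 anion could only bond to the fully substituted C4 next to the alkoxide, and it needs the absence of 1,4-elimination, which is secured because an oxide dianion at C3 cannot leave.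

Step 17
Reactants: 25 (3S,6R,7S)-germacra-1(10),4,11-triene-3,6-diol
Product: 26 (3S,6S,7S)-germacra-1(10),4-diene-3,6-diol (7-isopropyl; spatial arrangement unchanged)
Conditions: H2 (1 atm), RhCl(PPh3)3 (cat.), benzene, rt
Reagents that add atoms: none
Why: Homogeneous hydrogenation with RhCl(PPh3)3 is selective for the unhindered 1,1-disubstituted alkene over trisubstituted ones, so the isopropenyl group should become isopropyl while both ring alkenes and C7 stay untouched.

Step 18
Reactants: 26 (3S,6S,7S)-germacra-1(10),4-diene-3,6-diol; 27 senecioic acid (3-methylbut-2-enoic acid)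
Product: 28 (3S,6S,7S)-3-senecioyloxygermacra-1(10),4-dien-6-ol
Conditions: 27 (1.05 equiv), DCC, DMAP (cat.), CH2Cl2, −20 to 0 °C
Reagents that add atoms: none
Why: Steglich esterification with a slight excess of acid at low temperature should acylate the C3 hydroxyl, flanked by a CH2 and an sp2 carbon, in preference to the C6 hydroxyl, which lies gauche to the isopropyl group on C7.

Step 19
Reactants: 28 3-senecioyloxygermacra-1(10),4-dien-6-ol
Product: 29 (3S,4R,5R,6S,7S)-4,5-epoxy-3-senecioyloxygermacr-1(10)-en-6-ol (threo epoxy alcohol)
Conditions: VO(acac)2 (cat.), t-BuOOH, CH2Cl2, 0 °C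
Reagents that add atoms: tert-butyl hydroperoxide, CC(C)(C)OO
Why: Hydroxyl-directed vanadium-catalysed epoxidation: only C4=C5 is allylic to a free hydroxyl, and with H6 eclipsing the alkene to avoid 1,3-allylic strain with the C15 methyl the C6 hydroxyl sits on the outer face and C7 on the inner face, so oxygen should be delivered to the peripheral face to give the threo 4R,5R epoxy alcohol, while the C1=C10 alkene and the enoate are not addressed.

Step 20
Reactants: 29 threo epoxy alcohol
Product: 30 (3S,4R,5S,7S)-4,5-epoxy-3-senecioyloxygermacr-1(10)-en-6-one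
Conditions: DMP, pyridine, CH2Cl2, 0 °C to rt
Reagents that add atoms: none
Why: Dess–Martin oxidation with pyridine buffering gives the alpha,beta-epoxy ketone without base, so the oxirane, the ester and the enolisable C7 centre are preserved.

Step 21
Reactants: 30 4,5-epoxy-6-ketone
Product: 31 (3S,4R,5R,6R,7S)-4,5-epoxy-3-senecioyloxygermacr-1(10)-en-6-ol (erythro epoxy alcohol)
Conditions: Zn(BH4)2, Et2O, −20 °C
Reagents that add atoms: none
Why: Chelation-controlled reduction of an alpha,beta-epoxy ketone: zinc bridges the carbonyl and oxirane oxygens and hydride adds to the face away from oxirane carbon C4, which should give the erythro (anti) epoxy alcohol, that is C6 inverted relative to 29, while the enoate is not reduced.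

Step 22
Reactants: 31 erythro epoxy alcohol
Product: 32 target CNP0267399.1, (3S,4R,5R,6R,7S)-6-acetoxy-4,5-epoxy-3-senecioyloxygermacr-1(10)E-ene
Conditions: Ac2O, pyridine, DMAP (cat.), CH2Cl2, 0 °C to rt
Reagents that add atoms: acetic anhydride, CC(=O)OC(C)=O
Why: DMAP-catalysed acetylation of the remaining secondary hydroxyl gives the target without affecting any stereocentre.

Compound list
1 | prenol (3-methylbut-2-en-1-ol) | CC(C)=CCO | starting material
2 | prenyl tert-butyldiphenylsilyl ether | CC(C)=CCO[Si](c1ccccc1)(c1ccccc1)C(C)(C)C | intermediate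
3 | (E)-4-(tert-butyldiphenylsilyloxy)-2-methylbut-2-en-1-ol | OC/C(C)=C/CO[Si](c1ccccc1)(c1ccccc1)C(C)(C)C | intermediate
4 | (E)-4-(tert-butyldiphenylsilyloxy)-2-methylbut-2-enal | O=C/C(C)=C/CO[Si](c1ccccc1)(c1ccccc1)C(C)(C)C | intermediate
5 | geranyl acetate | CC(=O)OC/C=C(\C)CCC=C(C)C | starting material
6 | (2E,6E)-8-hydroxygeranyl acetate | CC(=O)OC/C=C(\C)CC/C=C(\C)CO | intermediate
7 | (2E,6E)-8-(tert-butyldimethylsilyloxy)geranyl acetate | CC(=O)OC/C=C(\C)CC/C=C(\C)CO[Si](C)(C)C(C)(C)C | intermediate
8 | (2E,6E)-8-(tert-butyldimethylsilyloxy)geraniol | OC/C=C(\C)CC/C=C(\C)CO[Si](C)(C)C(C)(C)C | intermediate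
9 | (2E,6E)-8-(tert-butyldimethylsilyloxy)geranyl methanesulfonate | CS(=O)(=O)OC/C=C(\C)CC/C=C(\C)CO[Si](C)(C)C(C)(C)C | intermediate
10 | (2E,6E)-8-(tert-butyldimethylsilyloxy)geranyl chloride | ClC/C=C(\C)CC/C=C(\C)CO[Si](C)(C)C(C)(C)C | intermediate
11 | (2E,6E)-8-(tert-butyldimethylsilyloxy)geranylbarium chloride | Cl[Ba]C/C=C(\C)CC/C=C(\C)CO[Si](C)(C)C(C)(C)C | intermediate
12 | racemic (2E,6E,10E)-3,7,11-trimethyldodeca-2,6,10-triene-1,4,12-triol 1-TBDPS 12-TBS ether (C3-OH; C6-OTBDPS; C12-OTBS) | CC(C)(C)[Si](c1ccccc1)(c1ccccc1)OC/C=C(\C)C(O)C/C=C(\C)CC/C=C(\C)CO[Si](C)(C)C(C)(C)C | intermediate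
13 | corresponding 4-ketone (C3 ketone, alpha-methyl enone) | CC(C)(C)[Si](c1ccccc1)(c1ccccc1)OC/C=C(\C)C(=O)C/C=C(\C)CC/C=C(\C)CO[Si](C)(C)C(C)(C)C | intermediate
14 | (S)-carbinol at C3 of the same chain (C6-OTBDPS; C12-OTBS) | CC(C)(C)[Si](c1ccccc1)(c1ccccc1)OC/C=C(\C)[C@@H](O)C/C=C(\C)CC/C=C(\C)CO[Si](C)(C)C(C)(C)C | intermediate
15 | (S)-C3 pivalate (C6-OTBDPS; C12-OTBS) | CC(C)(C)[Si](c1ccccc1)(c1ccccc1)OC/C=C(\C)[C@@H](OC(=O)C(C)(C)C)C/C=C(\C)CC/C=C(\C)CO[Si](C)(C)C(C)(C)C | intermediate
16 | (S)-C3 pivalate with free C12 hydroxyl (C6-OTBDPS) | CC(C)(C)[Si](c1ccccc1)(c1ccccc1)OC/C=C(\C)[C@@H](OC(=O)C(C)(C)C)C/C=C(\C)CC/C=C(\C)CO | intermediate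
17 | C12 methanesulfonate of 16 | CC(C)(C)[Si](c1ccccc1)(c1ccccc1)OC/C=C(\C)[C@@H](OC(=O)C(C)(C)C)C/C=C(\C)CC/C=C(\C)COS(C)(=O)=O | intermediate
18 | (S)-C3 pivalate C12 chloride (C6-OTBDPS) | CC(C)(C)[Si](c1ccccc1)(c1ccccc1)OC/C=C(\C)[C@@H](OC(=O)C(C)(C)C)C/C=C(\C)CC/C=C(\C)CCl | intermediate
19 | seco chloro alcohol: (S)-C3 pivalate with C6-OH and C12-Cl | OC/C=C(\C)[C@@H](OC(=O)C(C)(C)C)C/C=C(\C)CC/C=C(\C)CCl | intermediate
20 | sodium C6 alkoxide of 19 | [Na+].[O-]C/C=C(\C)[C@@H](OC(=O)C(C)(C)C)C/C=C(\C)CC/C=C(\C)CCl | intermediate
21 | (3S)-13-membered (E,E,E)-bis-allylic ether (O joins C6 and C12), C3 pivalate | CC(C)(C)C(=O)O[C@H]1C/C=C(\C)CC/C=C(\C)COC/C=C1\C | intermediate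
22 | (3S)-13-membered (E,E,E)-bis-allylic ether, free C3 hydroxyl | O[C@H]1C/C=C(\C)CC/C=C(\C)COC/C=C1\C | intermediate
23 | lithium C3 alkoxide of 22 | [Li]O[C@H]1C/C=C(\C)CC/C=C(\C)COC/C=C1\C | intermediate
24 | C6-lithiated lithium alkoxide of 22 (configuration at C6 not defined) | [Li]O[C@H]1C/C=C(\C)CC/C=C(\C)COC([Li])/C=C1\C | intermediate
25 | (3S,6R,7S)-germacra-1(10)E,4E,11-triene-3,6-diol | O[C@@H]1/C=C(\C)[C@@H](O)C/C=C(\C)CC[C@H]1C(C)=C | intermediate
26 | (3S,6S,7S)-germacra-1(10)E,4E-diene-3,6-diol | O[C@@H]1/C=C(\C)[C@@H](O)C/C=C(\C)CC[C@H]1C(C)C | intermediate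
27 | senecioic acid (3-methylbut-2-enoic acid) | CC(C)=CC(=O)O | starting material
28 | (3S,6S,7S)-3-senecioyloxygermacra-1(10)E,4E-dien-6-ol | O[C@@H]1/C=C(\C)[C@@H](OC(=O)C=C(C)C)C/C=C(\C)CC[C@H]1C(C)C | intermediate
29 | (3S,4R,5R,6S,7S)-4,5-epoxy-3-senecioyloxygermacr-1(10)E-en-6-ol (threo) | O[C@@H]1[C@H]2O[C@]2(C)[C@@H](OC(=O)C=C(C)C)C/C=C(\C)CC[C@H]1C(C)C | intermediate
30 | (3S,4R,5S,7S)-4,5-epoxy-3-senecioyloxygermacr-1(10)E-en-6-one | O=C1[C@H]2O[C@]2(C)[C@@H](OC(=O)C=C(C)C)C/C=C(\C)CC[C@H]1C(C)C | intermediate
31 | (3S,4R,5R,6R,7S)-4,5-epoxy-3-senecioyloxygermacr-1(10)E-en-6-ol (erythro) | O[C@H]1[C@H]2O[C@]2(C)[C@@H](OC(=O)C=C(C)C)C/C=C(\C)CC[C@H]1C(C)C | intermediate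
32 | CNP0267399.1, (3S,4R,5R,6R,7S)-6-acetoxy-4,5-epoxy-3-senecioyloxygermacr-1(10)E-ene | CC(=O)O[C@H]1[C@H]2O[C@]2(C)[C@@H](OC(=O)C=C(C)C)C/C=C(\C)CC[C@H]1C(C)C | target

Total step count: 22. Longest linear sequence: 20 steps (geranyl acetate 5 to target 32: steps 3 to 6, then 7 to 22).

Steps most likely to fail

1. Step 16 (the labelled step). What may go wrong: lithiation at C12 or at the C15 methyl in place of C6, a competing [1,2] shift, or too little facial control by the alkoxide, so that the C6/C7 pair forms with the wrong sense relative to C3. The fallback uses known chemistry and sets out from chloro alcohol 19. MnO2 in CH2Cl2 would oxidise the primary allylic alcohol to the chloro enal F1. Slow addition of this compound to CrCl2 in THF at room temperature is an intramolecular Nozaki–Hiyama–Kishi allylation, a closure known for ten-membered germacrane rings from farnesyl-type chloro aldehydes. It would turn the C12 chloride into an allylchromium species that adds through its gamma carbon C7 to the C6 aldehyde by way of a chair transition state. This makes the same C6-C7 bond, the same isopropenyl group and the same trans C6/C7 relationship, in the 3-pivaloyloxy germacratrienol F2. The pivalate would then be removed with i-Bu2AlH at −78 °C, and the route is rejoined at diol 25.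

2. Step 18. What may go wrong: loss of site selectivity, with acylation at C6 or at both hydroxyls. The fallback sets out from diol 26 and replaces the selective acylation by a selective unmasking. Both hydroxyls would be silylated with TESOTf and 2,6-lutidine to the bis(triethylsilyl) ether F3. PPTS in MeOH at −10 °C, stopped at partial conversion with recycling, should cleave the less hindered C3 silyl ether first and give the C6 mono(triethylsilyl) ether F4. Steglich esterification of its single free hydroxyl with 27 would give the silyl-protected senecioate F5, and HF·pyridine would remove the silyl group, so that the route is rejoined at monoester 28.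

3. Step 21. What may go wrong: hydride delivery from the wrong face if the ring conformation overrides chelation (which would return 29), or Lewis-acid opening of the oxirane. The fallback sets out from threo epoxy alcohol 29 and avoids the ketone. A Mitsunobu reaction with acetic acid (PPh3, DIAD, toluene, 0 °C to rt) would displace the activated C6 oxygen by acetate with SN2 inversion, which arrives directly at target 32 and bypasses 30 and 31; no new compound is made on this path (F0).

Further compounds
F1 | step 16 | (4S,2E,6E,10E)-12-chloro-3,7,11-trimethyl-1-oxododeca-2,6,10-trien-4-yl pivalate (chloro enal) | O=C/C=C(\C)[C@@H](OC(=O)C(C)(C)C)C/C=C(\C)CC/C=C(\C)CCl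
F2 | step 16 | (3S,6R,7S)-6-hydroxygermacra-1(10)E,4E,11-trien-3-yl pivalate | O[C@@H]1/C=C(\C)[C@@H](OC(=O)C(C)(C)C)C/C=C(\C)CC[C@H]1C(C)=C
F3 | step 18 | 3,6-bis(triethylsilyl) ether of diol 26 | CC[Si](CC)(CC)O[C@@H]1/C=C(\C)[C@@H](O[Si](CC)(CC)CC)C/C=C(\C)CC[C@H]1C(C)C
F4 | step 18 | 6-O-triethylsilyl ether of diol 26 (free C3 hydroxyl) | CC[Si](CC)(CC)O[C@@H]1/C=C(\C)[C@@H](O)C/C=C(\C)CC[C@H]1C(C)C
F5 | step 18 | 6-O-triethylsilyl ether of monoester 28 | CC[Si](CC)(CC)O[C@@H]1/C=C(\C)[C@@H](OC(=O)C=C(C)C)C/C=C(\C)CC[C@H]1C(C)C
F0 | step 21 | none | none
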